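(The earlier runs and the new flask come from a simulation on assumed constants; the scatter is artificial.)

The question for the flask with 39.0 mM of solid reagent is whether the excess of right-handed substrate reaches 99 % within 40 min.

* whether the excess of right-handed substrate over left-handed substrate among what is left of the two reaches 99 % by 40 min (yes / no)
* the highest excess of right-handed substrate over left-handed substrate among what is left of the two up to 40 min

the same everywhere: left-handed substrate 13 mM; right-handed substrate 13 mM

| flask | solid reagent | remark | time |
|---|---|---|---|
| Friday's | 20 mM | run made earlier |  |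
| Sunday's | 78 mM | run made earlier |  |
| flask | 39.0 mM |  | 40 min |

| run | time / min | right-handed substrate / % | left-handed substrate / % |
|---|---|---|---|
| Friday's | 2.50 | 48.8 | 25.9 |
| Friday's | 4.00 | 48.5 | 14.5 |
| Friday's | 6.00 | 47.0 | 7.0 |
| Friday's | 10.0 | 44.7 | 2.2 |
| Friday's | 15.0 | 43.3 | 0.3 |
| Friday's | 20.0 | 41.2 | 0 |
| Friday's | 30.0 | 38.9 | 0 |
| Sunday's | 2.50 | 49.1 | 25.5 |
| Sunday's | 4.00 | 48.6 | 14.9 |
| Sunday's | 6.00 | 47.3 | 7.5 |
| Sunday's | 10.0 | 44.7 | 1.6 |
| Sunday's | 15.0 | 42.5 | 0 |
| Sunday's | 20.0 | 39.2 | 0 |
| Sunday's | 30.0 | 34.6 | 0 |

(scatter of a reading: 0.3 percentage points)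

- partner is single-handed; left-handed substrate and right-handed substrate are mirror images of each other, charged as a racemate, each of them at the stated concentration
- given per volume of solution although it is solid: solid reagent
- at the start none of the solid reagent is in solution
- the handed part of partner does not stay in what it makes, so the products of the two hands are mirror images too

Friday's and Sunday's left-handed readings stand together, 7.0 % and 7.5 % at 6.00 min, so I carry their curve over to the flask, whose charge of solid reagent, 39.0 mM, stands between 20 mM and 78 mM. Friday's left-handed substrate falls at 0.374 min⁻¹, but Sunday's right-handed substrate falls at only 0.0130 min⁻¹, a selectivity factor of 28.8 as read. Their difference, 0.361 min⁻¹, is the clearing rate, the fall per minute in the natural logarithm of left-handed over right-handed substrate. The wanted excess needs that ratio at 0.00503, and Friday's ratio at 6.00 min is 0.149, so I reckon the flask gets there at 15.4 min, earlier than the limit.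

The forecast also says yes, with a top of 100 %, holding that “the reagent is effectively at a saturated solution level while solid remains”.

The flask gives yes and a top of >99.9 %, reaching 99 % at 14.3 min with right-handed substrate at 42.4 % of the two charged.

    solid reagent ⇌ partner, rate k1*(cs1 - [partner]) while solid is left; crystals form when [partner] > cs1 (solubility = 8.40 mM, k = 0.0270 s⁻¹)
    partner + right-handed substrate → right-handed product (k = 0.0260 M⁻¹ s⁻¹)
    left-handed product ⇌ right-handed product (k = 2.90 × 10⁻⁴ s⁻¹)
    partner + left-handed substrate → left-handed product (k = 0.860 M⁻¹ s⁻¹)

In the flask at 2.52 min, left-handed substrate has a half-life of 2.0 min by its step, much shorter than the 67 min of right-handed substrate by its own. The 0.361 min⁻¹ is the clearing rate as read from the earlier runs; these two half-lives give the flask 0.332 min⁻¹ at 2.52 min, and at 40.0 min the flask holds left-handed substrate at 0 % and right-handed substrate at 30.4 %.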